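## Structural features

Euchrenone a3 is a flavanone: aromatic ring A is fused through C4a and C8a to the dihydropyranone ring C (O1, C2, C3, C4=O), and ring B is attached at C2. Ring A is fully substituted, with hydroxyls at C5 and C7 and 3-methylbut-2-enyl (prenyl) groups at C6 and C8. Ring B carries a free 2'-hydroxyl and a 2,2-dimethyl-2H-pyran ring fused linearly across C4' (oxygen) and C5' (carbon), so only C3' and C6' remain as aromatic CH. C2 (S) is the only stereocentre and has no stereogenic neighbour. It is benzylic, β to the C4 ketone and bonded to O1, so base can erase it by retro-oxa-Michael opening to the chalcone, and strong acid can ionise the C2–O1 bond with help from the two oxygens of ring B. The two prenyl alkenes ortho to phenols (closed to chromans by acid, incompatible with hydrogenolysis or ozonolysis), the styrene-like chromene alkene and the free phenols are the fragile groups. The real difficulty is threefold: a hexasubstituted ring A with every substituent in a defined place, a linear rather than angular chromene, and a single configuration at C2 that must never pass through a base-exposed flavanone. The key step uses the O1–C8a bond: the bond to be made lies on the aryl side of O1, so a C2 carbinol of fixed configuration can be joined to a halogen-bearing C8a of ring A, closing ring C without touching any bond at C2.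

## Logic of the disconnections

**23 back to 22.** The three O–CH2 acetal bonds on O5, O7 and O2' are cut. The phenols must be masked against carbonate at 110 °C, a boron Lewis acid and an oxidant. Methoxymethyl ethers are base-stable, cannot migrate to a neighbouring alkoxide as silyl groups would, and need no hydrogenolysis. The demand is an acidolysis mild enough to spare the prenyl groups, the chromene and C2.

**22 back to 21.** The C4 carbonyl is taken back to the C4 carbinol. With a ketone at C4 the open-chain precursor would be a β-hydroxy ketone, open to retro-aldol cleavage and dehydration, and the flavanone itself would open under carbonate. The forward step needs a neutral oxidant for a hindered benzylic alcohol.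

**21 back to 20.** The O1–C8a bond is cut. Ring C opens, the stereocentre becomes an acyclic carbinol that aldol chemistry can set, and ring A becomes an aryl bromide. The forward step demands metal insertion into a C–Br bond flanked by two ortho substituents; site selectivity between the two hydroxyls is built in, because only one of them can form a six-membered ring.

**20 back to 19.** The C1–H bond is removed, returning to the ketone. A hydroxyl-directed reduction gives one defined diastereomer in an acidic medium that cannot cause retro-aldol cleavage. The demand is modest, because this centre is erased again on the way to 22.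

**19 back to 7 and 16.** The CH2–CH(OH) bond (C2–C3 of the flavanone) is cut. It is the one C–C bond at the stereocentre that can be formed with enantiocontrol from two achiral halves, and it divides the molecule into two arenes of similar size. The forward step must control the face of an aromatic aldehyde with a chiral boron enolate of a hindered methyl ketone.

**7 back to 6, 5, 3, 2 and 1.** Each prenyl alkene is cut to an allyl group (cross-metathesis), each aryl–CH2 bond to an O-allyl ether (Claisen rearrangement), and the aryl–acetyl bond to an acylation of 1. Direct double C-prenylation of the phenoxide of 2 would save two steps but gives mixtures of C- and O-alkylated products; the allyl route converges on one regioisomer because the acetyl group and the bromine block the other sites. The demand is two rearrangements at about 195 °C and a double metathesis.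

**16 back to 15, 13, 11, and 8 with 9.** The formyl C–C bond, the chromene alkene and the pyranone ring are cut in turn. Building the pyran ring by acylation and oxa-Michael addition fixes the ring oxygen and the free hydroxyl without ambiguity. This avoids the angular/linear problem of a propargyl ether rearrangement on a resorcinol. The demand is ortho-formylation at C6 rather than C8.

## Other disconnections considered

**Alternative 1:** The two aryl–CH2 bonds of the prenyl groups (C6 and C8) are cut. In the forward sense the bis(tert-prenyl) ether A1 is heated; two [3,3] shifts deliver both prenyl groups and free both ring-A phenols to give A2, which needs only desilylation to reach 23.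
- In its favour: both prenyl groups arrive in one metal-free step, ring A needs no protecting group afterwards, and there is neither a halogenated ring nor a hindered coupling.
- Against it here: A1 must be made by tertiary O-alkylation of a hydrogen-bonded 5-hydroxyl and a semi-hydrogenation next to a chromene, on a flavanone that opens under the base used for alkylation. The 7-O ether can also go to C6; the 5-O ether would then have to travel to C8 by a Claisen–Cope sequence, which delivers a reverse prenyl group. The source of the C2 configuration is left open.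
- Comparison: on step count for the prenyl pair the two plans are about equal (three operations each). On the final deprotection the alternative is better, one fluoride-labile silyl ether against three acetals. On stereochemical safety the chosen plan is better, because C2 stays a carbinol in a base-tolerant diol until ring C is closed.

**Alternative 2:** The C5'–CH bond of the chromene is cut (the O–CMe2 bond breaks and re-forms). Heating the 4'-O-(1,1-dimethylpropargyl) ether A3 triggers a propargyl Claisen shift, enolisation, a 1,5-hydrogen shift and an oxa-6π closure to give A4.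
- In its favour: ring B travels through the synthesis as a simple resorcinol-type arene, and the acid-sensitive chromene alkene appears only at the end. The ring-B sequence is shorter than the four steps to 16 here, and on that count the alternative is better.
- Against it: the shift can go to C3', between the two oxygens, as well as to C5', and only the bulk of the 2'-silyl ether steers it. A flavanone must survive both the basic propargylation and prolonged heating. Two different protecting groups must come off at the end.
- Comparison: mechanistically the pericyclic cascade is clean and metal-free, equal to the chosen key step in simplicity. Regiochemically the chosen plan is better, since 11 fixes the linear fusion by construction.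

**Alternative 3:** The C4a–C5 bond of ring A is cut. Mg(OCH3)2 turns the dihydropyranone A5 into its extended enolate, C4a acylates the terminal ester, and enolisation aromatises ring A to give A6.
- In its favour: no aromatic prenylation and no halogen, since both prenyl groups sit on sp3 carbons of the chain. Only one protecting group remains at the end, which is better than the chosen plan. C2 could come from a catalytic asymmetric hetero-Diels–Alder reaction of 16 with a Danishefsky-type diene, a source of configuration at least equal to, and probably better than, the boron aldol used here.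
- Against it: the doubly prenylated diketo ester chain on the dihydropyranone is a long linear construction with several acidic sites. A competing aldol closure of the C6 carbanion onto the C4 carbonyl would give a different arene. A β-alkoxy enone under a basic magnesium alkoxide can open by retro-oxa-Michael reaction and lose C2.
- Comparison: structurally the alternative avoids the hexasubstituted arene chemistry altogether. The chosen plan is shorter and its key step cannot affect C2.

Key step: step 12

Assumption: the enolate of 7 formed with (+)-Ipc2BCl (the reagent made from (−)-α-pinene) is taken to add to the Si face of aldehyde 16, which gives 3S. The configuration of 19 should be checked (for example as its Mosher esters); if the sense is opposite, (−)-Ipc2BCl is used in the same step.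

Remark on the structures: the C3 carbinol of 20 must be S to map onto 2S of 23, the anti diol is then 1S,3S and the ring-closed alcohol 2S,4S; these descriptors agree with the SMILES used below.

## Route

Step 1
Reactants: 1 5-bromoresorcinol
Product: 2 1-(2-bromo-4,6-dihydroxyphenyl)ethan-1-one
Conditions: AcOH (1.2 equiv), BF3·OEt2 (as medium), 90 °C; then aq. NaOAc
Reagents that add atoms: acetic acid CC(=O)O
Why: Friedel–Crafts acylation of a resorcinol (Nencki type); attack occurs para to one hydroxyl and ortho to the other, as with resorcinol itself, which puts the acetyl group next to bromine, while the site between the two hydroxyls is not acylated.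

Step 2
Reactants: 2 1-(2-bromo-4,6-dihydroxyphenyl)ethan-1-one
Product: 3 1-[2-bromo-4,6-bis(prop-2-en-1-yloxy)phenyl]ethan-1-one
Conditions: allyl bromide (2.6 equiv), K2CO3 (3 equiv), DMF, 60 °C
Reagents that add atoms: allyl bromide C=CCBr
Why: Williamson ether synthesis; excess allyl bromide in DMF also alkylates the hydrogen-bonded hydroxyl next to the acetyl group.

Step 3
Reactants: 3 1-[2-bromo-4,6-bis(prop-2-en-1-yloxy)phenyl]ethan-1-one
Product: 5 1-[2-bromo-4,6-dihydroxy-3,5-di(prop-2-en-1-yl)phenyl]ethan-1-one, via mono-rearranged allyl ether 4 (not isolated)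
Conditions: N,N-diethylaniline, 195 °C, sealed tube, argon
Reagents that add atoms: none
Why: Double aromatic Claisen rearrangement; the ether next to the acetyl group can shift only to C5 and the other ether then has only C3 left, and if the order is reversed the blocked ether reaches C3 by a Claisen–Cope sequence that gives the same unsubstituted allyl group, so every path converges on 5.

Step 4
Reactants: 5 1-[2-bromo-4,6-dihydroxy-3,5-di(prop-2-en-1-yl)phenyl]ethan-1-one
Product: 6 1-[2-bromo-4,6-bis(methoxymethoxy)-3,5-di(prop-2-en-1-yl)phenyl]ethan-1-one
Conditions: NaH (2.2 equiv), MOMCl (2.5 equiv), DMF, 0 °C to rt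
Reagents that add atoms: chloromethyl methyl ether COCCl
Why: O-alkylation of the bis-phenoxide to the methoxymethyl ethers; NaH is needed for the chelated and doubly flanked hydroxyls, and the phenols are deprotonated in preference to the far less acidic methyl ketone.

Step 5
Reactants: 6 1-[2-bromo-4,6-bis(methoxymethoxy)-3,5-di(prop-2-en-1-yl)phenyl]ethan-1-one
Product: 7 1-[2-bromo-4,6-bis(methoxymethoxy)-3,5-bis(3-methylbut-2-en-1-yl)phenyl]ethan-1-one
Conditions: 2-methylbut-2-ene (large excess), second-generation Grubbs catalyst (H2IMes)(PCy3)Cl2Ru=CHPh (5 mol%), CH2Cl2, 40 °C, sealed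
Reagents that add atoms: 2-methylbut-2-ene CC=C(C)C
Why: Olefin cross-metathesis of both terminal allyl groups with 2-methylbut-2-ene, the usual way to turn allyl into prenyl; the large excess of the trisubstituted alkene suppresses homodimerisation and propene escapes.

Step 6
Reactants: 8 resorcinol; 9 3-methylbut-2-enoic acid
Product: 11 7-hydroxy-2,2-dimethylchroman-4-one, via aryl enone 10 (not isolated)
Conditions: P2O5/MeSO3H (Eaton's reagent), 70 °C
Reagents that add atoms: none
Why: Friedel–Crafts acylation para to one hydroxyl, then intramolecular oxa-Michael addition of the ortho hydroxyl; the hydroxyl para to the ketone cannot cyclise and becomes the 7-hydroxyl, which fixes the later linear ring fusion.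

Step 7
Reactants: 11 7-hydroxy-2,2-dimethylchroman-4-one
Product: 13 2,2-dimethyl-2H-chromen-7-ol, via chromane-4,7-diol 12 (not isolated)
Conditions: NaBH4 (3 equiv), MeOH–THF, 0 °C to rt; 1 M HCl quench; crude diol, TsOH·H2O (2 mol%), toluene, 60 °C
Reagents that add atoms: none
Why: Borohydride reduction followed by acid-catalysed E1 dehydration of the benzylic alcohol, which ionises easily because the 7-oxygen is para to C4a.

Step 8
Reactants: 13 2,2-dimethyl-2H-chromen-7-ol
Product: 15 7-hydroxy-2,2-dimethyl-2H-chromene-6-carbaldehyde, via hydroxymethyl phenol 14 (not isolated)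
Conditions: MgCl2 (2 equiv), Et3N (4 equiv), (CH2O)n (6 equiv), MeCN, reflux
Reagents that add atoms: formaldehyde (as paraformaldehyde) C=O
Why: Magnesium-mediated ortho-formylation of a phenol (Casnati–Skattebøl); the magnesium phenoxide delivers formaldehyde to an ortho carbon and a second formaldehyde oxidises the benzylic alkoxide by hydride transfer, with C6 preferred over C8, which is wedged between the two oxygens.

Step 9
Reactants: 15 7-hydroxy-2,2-dimethyl-2H-chromene-6-carbaldehyde
Product: 16 7-(methoxymethoxy)-2,2-dimethyl-2H-chromene-6-carbaldehyde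
Conditions: MOMCl (1.5 equiv), i-Pr2NEt (2 equiv), CH2Cl2, 0 °C to rt
Reagents that add atoms: chloromethyl methyl ether COCCl
Why: Phenol protection as the methoxymethyl ether under amine base; the aldehyde and the chromene are untouched.

Step 10
Reactants: 7 1-[2-bromo-4,6-bis(methoxymethoxy)-3,5-bis(3-methylbut-2-en-1-yl)phenyl]ethan-1-one; 16 7-(methoxymethoxy)-2,2-dimethyl-2H-chromene-6-carbaldehyde
Product: 19 (3S)-1-[2-bromo-4,6-bis(methoxymethoxy)-3,5-bis(3-methylbut-2-en-1-yl)phenyl]-3-hydroxy-3-[7-(methoxymethoxy)-2,2-dimethyl-2H-chromen-6-yl]propan-1-one, via boron enolate 17 (not isolated), via boron aldolate 18 (not isolated)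
Conditions: (+)-Ipc2BCl (1.3 equiv), Et3N (1.6 equiv), Et2O, 0 °C; then 16, −78 to −20 °C; H2O2, MeOH, pH 7 buffer, 0 °C
Reagents that add atoms: none
Why: Reagent-controlled boron aldol reaction of a methyl ketone: Et3N and the chloroborane form the only possible enolate, which adds to the non-enolisable aldehyde through a cyclic six-membered transition state. The two isopinocampheyl groups on boron direct the enolate carbon to the Si face of the aldehyde, which sets 3S; buffered peroxide then cleaves the boron aldolate without acid or base.

Step 11
Reactants: 19 the (3S)-β-hydroxy ketone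
Product: 20 (1S,3S)-1-[2-bromo-4,6-bis(methoxymethoxy)-3,5-bis(3-methylbut-2-en-1-yl)phenyl]-3-[7-(methoxymethoxy)-2,2-dimethyl-2H-chromen-6-yl]propane-1,3-diol
Conditions: Me4NBH(OAc)3 (6 equiv), MeCN–AcOH (2:1), −30 to −20 °C
Reagents that add atoms: none
Why: Evans–Saksena hydroxyl-directed reduction: the C3 hydroxyl replaces an acetate on boron and hydride is delivered intramolecularly through a chair transition state, giving the anti diol and hence 1S. The cold acidic medium excludes retro-aldol cleavage, and because C1 is oxidised again in step 13, selectivity here affects only the homogeneity of 20 and 21.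

Step 12
Reactants: 20 the (1S,3S)-diol
Product: 21 (2S,4S)-5,7-bis(methoxymethoxy)-2-[7-(methoxymethoxy)-2,2-dimethyl-2H-chromen-6-yl]-6,8-bis(3-methylbut-2-en-1-yl)chroman-4-ol
Conditions: CuI (20 mol%), 3,4,7,8-tetramethyl-1,10-phenanthroline (40 mol%), Cs2CO3 (2.5 equiv), toluene (0.02 M), 110 °C, argon
Reagents that add atoms: none
Why: Ullmann-type, ligand-accelerated intramolecular O-arylation of a secondary alcohol by an aryl bromide; the closest known reaction is the CuI/phenanthroline etherification of aliphatic alcohols and its ring-closing use for chromans. Cs2CO3 converts the C3 hydroxyl of 20 (C2 of the flavan) into a monovalent copper alkoxide carried by the phenanthroline ligand, oxidative addition of the C8a–Br bond gives a trivalent aryl(alkoxo)copper species in a seven-membered metallacycle, and C–O reductive elimination forms O1–C8a. Ring C closes as a six-membered ring in the exo mode, the oxygen attacking the ipso carbon of the arene from a three-atom tether. No stereocentre is made: C2 keeps its S configuration because only its O–H bond takes part, and C4 is a spectator. The selectivity needed is between the two hydroxyls, and the substrate secures it, since the C1 hydroxyl could only close a four-membered ring. Bromine is meta to both alkoxy groups of ring A, so C8a is not deactivated towards oxidative addition, and intramolecularity offsets the two ortho substituents. The methoxymethyl ethers, the prenyl groups and the chromene are inert to carbonate in toluene, and a 1,3-diol cannot undergo retro-aldol cleavage or β-elimination.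

Step 13
Reactants: 21 the (2S,4S)-flavan-4-ol
Product: 22 (2S)-5,7-bis(methoxymethoxy)-2-[7-(methoxymethoxy)-2,2-dimethyl-2H-chromen-6-yl]-6,8-bis(3-methylbut-2-en-1-yl)chroman-4-one
Conditions: Dess–Martin periodinane (1.5 equiv), NaHCO3, CH2Cl2, 0 °C to rt
Reagents that add atoms: none
Why: Dess–Martin oxidation of the secondary benzylic alcohol under buffered, near-neutral conditions; C2 is not alpha to the new carbonyl and no base is present to open ring C, so the 2S centre is untouched.

Step 14
Reactants: 22 the tris(methoxymethyl) flavanone
Product: 23 euchrenone a3, (2S)-5,7-dihydroxy-2-(7-hydroxy-2,2-dimethyl-2H-chromen-6-yl)-6,8-bis(3-methylbut-2-en-1-yl)chroman-4-one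
Conditions: 3 M aq. HCl (cat. to few equiv), MeOH–THF, 40 °C, stopped at full conversion
Reagents that add atoms: none
Why: Acid-catalysed acetal exchange removes the three methoxymethyl groups as dimethoxymethane; dilute acid at mild temperature is chosen so that the prenyl groups do not cyclise onto the freed phenols, methanol does not add to the chromene and ring C does not open.

## Compound list

1 | 5-bromoresorcinol | Oc1cc(O)cc(Br)c1 | starting material
2 | 1-(2-bromo-4,6-dihydroxyphenyl)ethan-1-one | CC(=O)c1c(O)cc(O)cc1Br | intermediate
3 | 1-[2-bromo-4,6-bis(prop-2-en-1-yloxy)phenyl]ethan-1-one | CC(=O)c1c(OCC=C)cc(OCC=C)cc1Br | intermediate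
4 | 1-[6-bromo-2-hydroxy-3-(prop-2-en-1-yl)-4-(prop-2-en-1-yloxy)phenyl]ethan-1-one (mono-rearranged allyl ether) | CC(=O)c1c(O)c(CC=C)c(OCC=C)cc1Br | intermediate
5 | 1-[2-bromo-4,6-dihydroxy-3,5-di(prop-2-en-1-yl)phenyl]ethan-1-one | CC(=O)c1c(O)c(CC=C)c(O)c(CC=C)c1Br | intermediate
6 | 1-[2-bromo-4,6-bis(methoxymethoxy)-3,5-di(prop-2-en-1-yl)phenyl]ethan-1-one | CC(=O)c1c(OCOC)c(CC=C)c(OCOC)c(CC=C)c1Br | intermediate
7 | 1-[2-bromo-4,6-bis(methoxymethoxy)-3,5-bis(3-methylbut-2-en-1-yl)phenyl]ethan-1-one | CC(=O)c1c(OCOC)c(CC=C(C)C)c(OCOC)c(CC=C(C)C)c1Br | intermediate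
8 | resorcinol | Oc1cccc(O)c1 | starting material
9 | 3-methylbut-2-enoic acid | CC(C)=CC(=O)O | starting material
10 | 1-(2,4-dihydroxyphenyl)-3-methylbut-2-en-1-one (aryl enone) | CC(C)=CC(=O)c1ccc(O)cc1O | intermediate
11 | 7-hydroxy-2,2-dimethylchroman-4-one | O=C1CC(C)(C)Oc2cc(O)ccc12 | intermediate
12 | 2,2-dimethylchromane-4,7-diol (racemic) | OC1CC(C)(C)Oc2cc(O)ccc12 | intermediate
13 | 2,2-dimethyl-2H-chromen-7-ol | Oc1ccc2C=CC(C)(C)Oc2c1 | intermediate
14 | 6-(hydroxymethyl)-2,2-dimethyl-2H-chromen-7-ol | OCc1cc2C=CC(C)(C)Oc2cc1O | intermediate
15 | 7-hydroxy-2,2-dimethyl-2H-chromene-6-carbaldehyde | O=Cc1cc2C=CC(C)(C)Oc2cc1O | intermediate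
16 | 7-(methoxymethoxy)-2,2-dimethyl-2H-chromene-6-carbaldehyde | O=Cc1cc2C=CC(C)(C)Oc2cc1OCOC | intermediate
17 | bis(isopinocampheyl)boron enolate of 7 | C=C(OB([C@H]1C[C@H]2C[C@@H]([C@@H]1C)C2(C)C)[C@H]1C[C@H]2C[C@@H]([C@@H]1C)C2(C)C)c1c(Br)c(CC=C(C)C)c(OCOC)c(CC=C(C)C)c1OCOC | intermediate
18 | bis(isopinocampheyl)boron aldolate of 19 (3S) | O=C(C[C@H](OB([C@H]1C[C@H]2C[C@@H]([C@@H]1C)C2(C)C)[C@H]1C[C@H]2C[C@@H]([C@@H]1C)C2(C)C)c1cc2C=CC(C)(C)Oc2cc1OCOC)c1c(Br)c(CC=C(C)C)c(OCOC)c(CC=C(C)C)c1OCOC | intermediate
19 | (3S)-1-[2-bromo-4,6-bis(methoxymethoxy)-3,5-bis(3-methylbut-2-en-1-yl)phenyl]-3-hydroxy-3-[7-(methoxymethoxy)-2,2-dimethyl-2H-chromen-6-yl]propan-1-one | CC(C)=CCc1c(OCOC)c(CC=C(C)C)c(Br)c(C(=O)C[C@H](O)c2cc3C=CC(C)(C)Oc3cc2OCOC)c1OCOC | intermediate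
20 | (1S,3S)-1-[2-bromo-4,6-bis(methoxymethoxy)-3,5-bis(3-methylbut-2-en-1-yl)phenyl]-3-[7-(methoxymethoxy)-2,2-dimethyl-2H-chromen-6-yl]propane-1,3-diol | O[C@H](c2c(Br)c(CC=C(C)C)c(OCOC)c(CC=C(C)C)c2OCOC)C[C@H](O)c3cc4c(cc3OCOC)OC(C)(C)C=C4 | intermediate
21 | (2S,4S)-5,7-bis(methoxymethoxy)-2-[7-(methoxymethoxy)-2,2-dimethyl-2H-chromen-6-yl]-6,8-bis(3-methylbut-2-en-1-yl)chroman-4-ol | O[C@H]1C[C@@H](c3cc4c(cc3OCOC)OC(C)(C)C=C4)Oc2c(CC=C(C)C)c(OCOC)c(CC=C(C)C)c(OCOC)c12 | intermediate
22 | (2S)-5,7-bis(methoxymethoxy)-2-[7-(methoxymethoxy)-2,2-dimethyl-2H-chromen-6-yl]-6,8-bis(3-methylbut-2-en-1-yl)chroman-4-one | O=C1C[C@@H](c3cc4c(cc3OCOC)OC(C)(C)C=C4)Oc2c(CC=C(C)C)c(OCOC)c(CC=C(C)C)c(OCOC)c12 | intermediate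
23 | euchrenone a3 | CC(C)=CCc1c(O)c(CC=C(C)C)c2c(c1O)C(=O)C[C@@H](c1cc3c(cc1O)OC(C)(C)C=C3)O2 | target

## Step count and least certain steps

Total step count: 14. Longest linear sequence: 10 (steps 1–5, then 10–14); the ring-B branch (steps 6–9) joins at step 10.

**Step 12 (key step).** Oxidative addition of copper into a C–Br bond flanked by the carbinol side chain and a prenyl group may be slow. Prolonged heating then invites hydrodebromination and thermal decomposition. Fallback, from 20 back to 21: a palladium-catalysed intramolecular etherification with Pd(OAc)2 (5 mol%), racemic 2-(di-tert-butylphosphino)-1,1'-binaphthyl, Cs2CO3, toluene, 70 °C. This is a change of metal and of elementary steps rather than of conditions. Zerovalent palladium inserts into hindered aryl bromides far more readily than monovalent copper, and the bulky phosphine drives C–O reductive elimination from the divalent aryl(alkoxo)palladium intermediate. C2 is again not touched. This fallback makes no new compound (F0).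

**Step 10.** The facial selectivity of diisopinocampheylboron enolates of methyl ketones is often only moderate. Enolisation of the twisted, doubly ortho-substituted ketone may be sluggish, and the sense of induction rests on the assumption stated above. Fallback, from 7 and 16 back to 19:
- Claisen–Schmidt condensation (KOH, EtOH, rt) gives the (E)-chalcone F1.
- Copper-catalysed enantioselective conjugate borylation (CuCl, NaOt-Bu, a Josiphos-type bisphosphine, B2pin2, MeOH, THF, rt) gives the (S)-β-boryl ketone F2. The ligand enantiomer is chosen to give S, and the enone reacts far faster than the aryl bromide.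
- Oxidation with NaBO3·4H2O in THF–water proceeds with retention at carbon and gives 19.

**Step 8.** Formylation may also occur at C8 or twice, and the electron-rich chromene may suffer under prolonged heating. Fallback, from 9 back to 16, with the position of the aldehyde fixed by a bromine from the start:
- Purchased 4-bromoresorcinol F3 replaces 8 and is acylated and cyclised with 9 (P2O5/MeSO3H, 70 °C) to 6-bromo-7-hydroxy-2,2-dimethylchroman-4-one F4.
- MOMCl and i-Pr2NEt give 6-bromo-7-(methoxymethoxy)-2,2-dimethylchroman-4-one F5.
- NaBH4 gives 6-bromo-7-(methoxymethoxy)-2,2-dimethylchroman-4-ol F6.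
- MsCl and Et3N eliminate to 6-bromo-7-(methoxymethoxy)-2,2-dimethyl-2H-chromene F7.
- Bromine–lithium exchange (n-BuLi, THF, −78 °C) and quenching with DMF give 16.

**Step 14.** Under protic acid the prenyl groups may cyclise onto the freed ortho phenols, methanol may add across the chromene, cleavage of the doubly flanked 7-O acetal may lag, and ring C may open and re-close with loss of configuration at C2. Fallback, from 22 back to 23: aprotic acetal exchange with TMSOTf and 2,2'-bipyridyl in MeCN at 0 °C converts the three aryl methoxymethyl ethers into the tris(trimethylsilyl) ether F8. The buffered aqueous work-up then hydrolyses F8 to 23 without any strong Brønsted acid.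

## Further compounds

F0 | step 12 | none | none
F1 | step 10 | (E)-1-[2-bromo-4,6-bis(methoxymethoxy)-3,5-bis(3-methylbut-2-en-1-yl)phenyl]-3-[7-(methoxymethoxy)-2,2-dimethyl-2H-chromen-6-yl]prop-2-en-1-one | CC(C)=CCc1c(OCOC)c(CC=C(C)C)c(Br)c(C(=O)/C=C/c2cc3C=CC(C)(C)Oc3cc2OCOC)c1OCOC
F2 | step 10 | (3S)-1-[2-bromo-4,6-bis(methoxymethoxy)-3,5-bis(3-methylbut-2-en-1-yl)phenyl]-3-[7-(methoxymethoxy)-2,2-dimethyl-2H-chromen-6-yl]-3-(4,4,5,5-tetramethyl-1,3,2-dioxaborolan-2-yl)propan-1-one | CC(C)=CCc1c(OCOC)c(CC=C(C)C)c(Br)c(C(=O)C[C@H](B2OC(C)(C)C(C)(C)O2)c2cc3C=CC(C)(C)Oc3cc2OCOC)c1OCOC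
F3 | step 8 | 4-bromoresorcinol (purchased) | Oc1ccc(Br)c(O)c1
F4 | step 8 | 6-bromo-7-hydroxy-2,2-dimethylchroman-4-one | O=C1CC(C)(C)Oc2cc(O)c(Br)cc12
F5 | step 8 | 6-bromo-7-(methoxymethoxy)-2,2-dimethylchroman-4-one | O=C1CC(C)(C)Oc2cc(OCOC)c(Br)cc12
F6 | step 8 | 6-bromo-7-(methoxymethoxy)-2,2-dimethylchroman-4-ol (racemic) | OC1CC(C)(C)Oc2cc(OCOC)c(Br)cc12
F7 | step 8 | 6-bromo-7-(methoxymethoxy)-2,2-dimethyl-2H-chromene | COCOc1cc2OC(C)(C)C=Cc2cc1Br
F8 | step 14 | (2S)-5,7-bis(trimethylsilyloxy)-2-[2,2-dimethyl-7-(trimethylsilyloxy)-2H-chromen-6-yl]-6,8-bis(3-methylbut-2-en-1-yl)chroman-4-one | CC(C)=CCc1c(O[Si](C)(C)C)c(CC=C(C)C)c2c(c1O[Si](C)(C)C)C(=O)C[C@@H](c1cc3c(cc1O[Si](C)(C)C)OC(C)(C)C=C3)O2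
A1 | alternative 1 | (2S)-2-[2,2-dimethyl-7-(triisopropylsilyloxy)-2H-chromen-6-yl]-5,7-bis[(2-methylbut-3-en-2-yl)oxy]chroman-4-one | O=C1C[C@@H](c3cc4c(cc3O[Si](C(C)C)(C(C)C)C(C)C)OC(C)(C)C=C4)Oc2cc(OC(C)(C)C=C)cc(OC(C)(C)C=C)c12
A2 | alternative 1 | 2'-O-triisopropylsilyl euchrenone a3 | O=C1C[C@@H](c3cc4c(cc3O[Si](C(C)C)(C(C)C)C(C)C)OC(C)(C)C=C4)Oc2c(CC=C(C)C)c(O)c(CC=C(C)C)c(O)c12
A3 | alternative 2 | (2S)-5,7-bis(methoxymethoxy)-6,8-bis(3-methylbut-2-en-1-yl)-2-[4-(2-methylbut-3-yn-2-yloxy)-2-(triisopropylsilyloxy)phenyl]chroman-4-one | O=C1C[C@@H](c3ccc(OC(C)(C)C#C)cc3O[Si](C(C)C)(C(C)C)C(C)C)Oc2c(CC=C(C)C)c(OCOC)c(CC=C(C)C)c(OCOC)c12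
A4 | alternative 2 | 2'-O-triisopropylsilyl-5,7-bis(methoxymethyl) ether of euchrenone a3 | O=C1C[C@@H](c3cc4c(cc3O[Si](C(C)C)(C(C)C)C(C)C)OC(C)(C)C=C4)Oc2c(CC=C(C)C)c(OCOC)c(CC=C(C)C)c(OCOC)c12
A5 | alternative 3 | methyl 4-{(2S)-2-[7-(methoxymethoxy)-2,2-dimethyl-2H-chromen-6-yl]-4-oxo-3,4-dihydro-2H-pyran-6-yl}-2,4-bis(3-methylbut-2-en-1-yl)-3-oxobutanoate (side-chain centres unassigned) | COC(=O)C(CC=C(C)C)C(=O)C(CC=C(C)C)C1=CC(=O)C[C@@H](c2cc3C=CC(C)(C)Oc3cc2OCOC)O1
A6 | alternative 3 | 2'-O-methoxymethyl euchrenone a3 | O=C1C[C@@H](c3cc4c(cc3OCOC)OC(C)(C)C=C4)Oc2c(CC=C(C)C)c(O)c(CC=C(C)C)c(O)c12
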